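**Retrosynthetic overview**
1. Locants (eudesmane style): C10 = angular C–CH3, C5 = ring-fusion CH, C7 = CH bearing C11(CH3)2OH, C3 = C(CH3)(OAr). Ring A = C1–C2–C3–C4–C5–C10, ring B = C5–C6–C7–C8–C9–C10, and β is the face of the C10 methyl group.
2. End game: Si–O cleavage, then the para C–allyl bond (Suzuki–Miyaura on ArCl), the biaryl bond (Suzuki–Miyaura on ArBr), and the aryl–O bond from the tertiary 3α-alkoxide of 13 and a diaryliodonium salt.
3. Ring A of 13 comes from the cyclopentane C1–C2–C3–C5–C10 of tricycle 11 by one-electron oxidation, H2O attack at C3, scission of C3–C5 and H-atom transfer to C5. The cyclopropane CH2 becomes C4 (5 → 6).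
4. Enabling feature: C3–C5 is the zero bridge of a bicyclo[3.1.0]hexane and the only cyclopropane bond between two fully alkylated carbons, so it is the bond that gives up the electron. Its rear side is free at C3 and buried under ring B and C10 at C5.
5. Ring order: ring B from (+)-dihydrocarvone (C7), C10 by auxiliary-controlled Michael addition, cyclopentene by McMurry coupling of the 1,5-diketone, cyclopropane by Simmons–Smith reaction anti to C10–CH3, ring A by expansion, arenes last.

Key step: step 7

Remark: commercial (+)-dihydrocarvone is a mixture of C2 epimers. This is taken as harmless because C2 is planarised in the enamine tautomer of 3.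

**Step 1**
Reactants: 1 (+)-dihydrocarvone; 2 (R)-1-phenylethylamine
Product: 3 N-[(R)-1-phenylethyl] ketimine of 1
Conditions: TsOH (cat.), toluene, reflux, Dean–Stark
Reagents that add atoms: none
Why: Acid-catalysed ketimine condensation with azeotropic removal of water; the stereocentre next to C=N is labile and is reset in step 2, and C7 is untouched.

**Step 2**
Reactants: 3 ketimine; 4 methyl vinyl ketone
Product: 6 (2S,5R)-2-methyl-2-(3-oxobutyl)-5-(prop-1-en-2-yl)cyclohexan-1-one, via adduct ketimine 5 (not isolated)
Conditions: THF, 40 °C; then dilute aq. AcOH, rt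
Reagents that add atoms: water, O
Why: Asymmetric Michael addition of a chiral ketimine through its more substituted secondary enamine tautomer (aza-ene-like, chair-shaped transition state): the (R)-phenylethyl group and the equatorial isopropenyl group both leave the α face open, so C1 should add there and the C10 methyl group ends β, cis to the C7 substituent, and mild aqueous acid then hydrolyses 5 without aldol closure.

**Step 3**
Reactants: 6 1,5-diketone
Product: 7 3,7a-dimethyl-5-(prop-1-en-2-yl)-2,4,5,6,7,7a-hexahydro-1H-indene (C3=C5 alkene; C10-CH3 β; C7 isopropenyl β)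
Conditions: TiCl3(DME)1.5, Zn–Cu, DME, reflux, slow addition of 6
Reagents that add atoms: none
Why: Intramolecular McMurry coupling (ketyl dimerisation on low-valent titanium, then deoxygenation) closes five-membered rings well and leaves isolated alkenes alone; high dilution and the non-basic medium should hold back the competing aldol path, and no stereocentre is made.

**Step 4**
Reactants: 7 diene
Product: 9 tertiary alcohol 2-[3,7a-dimethyl-hexahydro-1H-inden-5-yl]propan-2-ol (C3=C5 alkene kept), via tertiary hydroperoxide 8 (not isolated)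
Conditions: Mn(dpm)3 (cat.), PhSiH3, O2 (1 atm), i-PrOH–CH2Cl2, 0 °C; then PPh3
Reagents that add atoms: dioxygen, O=O
Why: Mukaiyama hydration (metal-hydride H-atom transfer, O2 capture, reduction of the peroxide) is Markovnikov-selective and should pick the accessible 1,1-disubstituted alkene over the shielded tetrasubstituted one; C7 is not touched.

**Step 5**
Reactants: 9 tertiary alcohol
Product: 10 triethylsilyl ether of 9
Conditions: TESOTf, 2,6-lutidine, CH2Cl2, −78 to 0 °C
Reagents that add atoms: triethylsilyl triflate, CC[Si](CC)(CC)OS(=O)(=O)C(F)(F)F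
Why: Silylation of a tertiary alcohol with the silyl triflate and a hindered base; the ether masks O-11 as a nucleophile in step 7 and as an alkoxide in step 9.

**Step 6**
Reactants: 10 tetrasubstituted alkene
Product: 11 tricycle (CH2 = C4 bridging C3 and C5 on the α face; C3-CH3 β; C10-CH3 β)
Conditions: Et2Zn, CH2I2, ClCH2CH2Cl, 0 to 40 °C
Reagents that add atoms: diiodomethane, ICI
Why: Simmons–Smith cyclopropanation (Furukawa variant), a concerted syn methylene transfer that favours electron-rich alkenes; the axial C10 methyl group blocks the β face, so CH2 should add to the α face and set C3 and C5 together.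

**Step 7**
Reactants: 11 tricycle
Product: 13 3α-hydroxy-3β,10β-dimethyl-7β-[2-(triethylsilyloxy)propan-2-yl]-5αH-decalin (trans), via C5 radical 12 (not isolated)
Conditions: 3,6-di-tert-butyl-9-mesityl-10-phenylacridinium BF4 (5 mol%), (PhS)2 (10 mol%), H2O (20 equiv), MeCN–CH2Cl2, 450 nm LED, rt
Reagents that add atoms: water, O
Why: Proposed new method: the excited acridinium (about +2.1 V vs SCE) should take one electron from the most electron-rich σ-bond of 11, the C3–C5 bond between the two fully alkylated cyclopropane carbons; water then attacks C3 from the rear of this weakened bond (three-electron SN2), C3–C5 breaks, the cyclopentane C1–C2–C3–C5–C10 becomes the cyclohexane C1–C2–C3–C4–C5–C10, and the C5 radical 12 takes H from PhSH while reduced acridine and PhS• close both catalytic cycles. The closest known reaction types are the nucleophilic opening of aryl- and polyalkylcyclopropane radical cations (photoinduced or anodic, cleavage of the most substituted bond, inversion even at tertiary carbon) and the acridinium/thiol hydrofunctionalisation of alkenes; joining them on a purely alkyl-substituted bicyclo[3.1.0]hexane is new. No ring bond is made, so no closure mode applies: ring A is released by scission of the zero bridge and the former cyclopropane CH2 becomes C4. C3 is set by inversion, because the cyclopropane CH2 lies on the α face and the rear of C3–C5 therefore leads oxygen into the α (axial) position and leaves CH3 β (equatorial), and C5 is set by H-atom transfer to the α face, anti to the axial C10 methyl group, which gives the trans-decalin. The step needs attack at C3 and not C5, and cleavage of C3–C5 and not of a bond to CH2: the rear of C5 points into ring B below C10 and is closed, and charge and spin sit on the two tertiary carbons, whereas protic or metal electrophiles would attack the CH2 corner. The silyl ether keeps O-11 from competing as an internal nucleophile, and no alkene or arene that is easier to oxidise is present, which is also why water and not the phenol is the nucleophile here.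

**Step 8**
Reactants: 14 2-bromo-4-chloro-1-iodobenzene; 15 1,3,5-trimethoxybenzene
Product: 17 (2-bromo-4-chlorophenyl)(2,4,6-trimethoxyphenyl)iodonium tosylate, via hydroxy(tosyloxy)iodoarene 16 (not isolated)
Conditions: mCPBA, TsOH·H2O, MeCN, 75 °C; then 15, 75 °C
Reagents that add atoms: 4-methylbenzenesulfonic acid, Cc1ccc(S(=O)(=O)O)cc1
Why: One-pot oxidation of the aryl iodide to the hydroxy(tosyloxy)-λ3-iodane and electrophilic substitution on the electron-rich arene, a standard entry to unsymmetrical diaryliodonium salts that carry a trimethoxyphenyl dummy group.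

**Step 9**
Reactants: 13 3α-carbinol; 17 iodonium tosylate
Product: 18 2-bromo-4-chlorophenyl ether of 13 (O at C3 α)
Conditions: NaHMDS, toluene, 0 °C; then 17, rt to 40 °C
Reagents that add atoms: none
Why: Metal-free O-arylation of a tertiary alkoxide with a diaryliodonium salt (ligand exchange at iodine, then ligand coupling): the electron-poor, ortho-substituted aryl group is transferred and the trimethoxyphenyl group leaves as aryl iodide, and since the C3–O bond is not touched the configuration is kept.

**Step 10**
Reactants: 19 4-bromophenol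
Product: 20 allyl 4-bromophenyl ether
Conditions: allyl bromide, K2CO3, acetone, reflux
Reagents that add atoms: allyl bromide, C=CCBr
Why: Williamson ether synthesis on a phenoxide with a reactive allylic halide.

**Step 11**
Reactants: 20 allyl aryl ether
Product: 22 2-allyl-4-bromophenol, via ortho-dienone 21 (not isolated)
Conditions: N,N-diethylaniline, 200 °C
Reagents that add atoms: none
Why: Aromatic Claisen rearrangement ([3,3]-sigmatropic shift, then tautomerisation) delivers the allyl group to a free ortho position.

**Step 12**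
Reactants: 22 2-allyl-4-bromophenol
Product: 23 triisopropylsilyl ether of 22
Conditions: TIPSCl, imidazole, DMF, rt
Reagents that add atoms: chlorotriisopropylsilane, CC(C)[Si](Cl)(C(C)C)C(C)C
Why: Standard silylation; the bulky triisopropylsilyl group should survive the basic aqueous coupling steps and falls with fluoride at the end.

**Step 13**
Reactants: 23 aryl bromide
Product: 24 pinacol boronate of 23 (B in place of Br)
Conditions: B2pin2, Pd(dppf)Cl2 (cat.), KOAc, dioxane, 85 °C
Reagents that add atoms: bis(pinacolato)diboron, CC1(C)OB(B2OC(C)(C)C(C)(C)O2)OC1(C)C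
Why: Miyaura borylation of an aryl bromide; the weak base acetate avoids homocoupling and allyl migration.

**Step 14**
Reactants: 18 aryl bromide; 24 boronate
Product: 25 5-chloro-biaryl ether (3'-allyl; 4'-OTIPS; O-11 TES)
Conditions: Pd(dppf)Cl2 (cat.), K3PO4, dioxane–H2O, 85 °C
Reagents that add atoms: none
Why: Suzuki–Miyaura coupling in which oxidative addition picks C–Br over the electron-rich C–Cl bond with a catalyst of moderate activity, so the biaryl bond forms only ortho to the ether oxygen.

**Step 15**
Reactants: 25 aryl chloride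
Product: 26 bis-silylated target (5-allyl; 3'-allyl)
Conditions: allylB(pin), XPhos Pd G3 (cat.), K3PO4, THF–H2O, 60 °C
Reagents that add atoms: allylboronic acid pinacol ester, C=CCB1OC(C)(C)C(C)(C)O1
Why: Suzuki–Miyaura allylation of an aryl chloride with a bulky biarylphosphine palladium catalyst; the moderate temperature should keep both allyl groups from moving into conjugation.

**Step 16**
Reactants: 26 bis-silyl ether
Product: 27 target CNP0342687.1
Conditions: TBAF, THF, rt to 45 °C
Reagents that add atoms: none
Why: Fluoride-induced cleavage of both silyl ethers under non-acidic conditions, which the acid-labile tertiary alkyl aryl ether and the allyl groups tolerate.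

**Compound list**
1 | (+)-dihydrocarvone, (2R,5R)-2-methyl-5-(prop-1-en-2-yl)cyclohexan-1-one | C[C@@H]1CC[C@@H](C(C)=C)CC1=O | starting material
2 | (R)-1-phenylethylamine | C[C@@H](N)c1ccccc1 | starting material
3 | N-[(R)-1-phenylethyl] ketimine of 1 | C[C@@H]1CC[C@@H](C(C)=C)CC1=N[C@H](C)c1ccccc1 | intermediate
4 | methyl vinyl ketone | C=CC(C)=O | starting material
5 | ketimine of 6 (Michael adduct, not isolated) | CC(=O)CC[C@]1(C)CC[C@@H](C(C)=C)CC1=N[C@H](C)c1ccccc1 | intermediate
6 | (2S,5R)-2-methyl-2-(3-oxobutyl)-5-(prop-1-en-2-yl)cyclohexan-1-one | CC(=O)CC[C@]1(C)CC[C@@H](C(C)=C)CC1=O | intermediate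
7 | 3,7a-dimethyl-5-(prop-1-en-2-yl)-2,4,5,6,7,7a-hexahydro-1H-indene | CC1=C2C[C@H](C(C)=C)CC[C@@]2(C)CC1 | intermediate
8 | tertiary hydroperoxide at C11 (not isolated) | CC1=C2C[C@H](C(C)(C)OO)CC[C@@]2(C)CC1 | intermediate
9 | tertiary alcohol at C11 | CC1=C2C[C@H](C(C)(C)O)CC[C@@]2(C)CC1 | intermediate
10 | triethylsilyl ether of 9 | CC1=C2C[C@H](C(C)(C)O[Si](CC)(CC)CC)CC[C@@]2(C)CC1 | intermediate
11 | tricycle, CH2 bridging C3 and C5 on the α face | C[C@@]12CC[C@]3(C)CC[C@@H](C(C)(C)O[Si](CC)(CC)CC)C[C@]31C2 | intermediate
12 | ring-expanded C5 radical (not isolated) | O[C@]1(C)CC[C@]2(C)CC[C@@H](C(C)(C)O[Si](CC)(CC)CC)C[C]2C1 | intermediate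
13 | 3α-hydroxy-3β,10β-dimethyl-7β-[2-(triethylsilyloxy)propan-2-yl]-5αH-decalin | O[C@]1(C)CC[C@]2(C)CC[C@@H](C(C)(C)O[Si](CC)(CC)CC)C[C@H]2C1 | intermediate
14 | 2-bromo-4-chloro-1-iodobenzene | Clc1ccc(I)c(Br)c1 | starting material
15 | 1,3,5-trimethoxybenzene | COc1cc(OC)cc(OC)c1 | starting material
16 | (2-bromo-4-chlorophenyl)(hydroxy)(tosyloxy)-λ3-iodane (not isolated) | Cc1ccc(S(=O)(=O)OI(O)c2ccc(Cl)cc2Br)cc1 | intermediate
17 | (2-bromo-4-chlorophenyl)(2,4,6-trimethoxyphenyl)iodonium tosylate | COc1cc(OC)c([I+]c2ccc(Cl)cc2Br)c(OC)c1.Cc1ccc(S(=O)(=O)[O-])cc1 | intermediate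
18 | 2-bromo-4-chlorophenyl ether of 13 | Clc1ccc(O[C@]2(C)CC[C@]3(C)CC[C@@H](C(C)(C)O[Si](CC)(CC)CC)C[C@H]3C2)c(Br)c1 | intermediate
19 | 4-bromophenol | Oc1ccc(Br)cc1 | starting material
20 | allyl 4-bromophenyl ether | C=CCOc1ccc(Br)cc1 | intermediate
21 | 6-allyl-4-bromocyclohexa-2,4-dien-1-one (not isolated) | O=C1C=CC(Br)=CC1CC=C | intermediate
22 | 2-allyl-4-bromophenol | C=CCc1cc(Br)ccc1O | intermediate
23 | (2-allyl-4-bromophenoxy)triisopropylsilane | C=CCc1cc(Br)ccc1O[Si](C(C)C)(C(C)C)C(C)C | intermediate
24 | 3-allyl-4-(triisopropylsilyloxy)phenylboronic acid pinacol ester | C=CCc1cc(B2OC(C)(C)C(C)(C)O2)ccc1O[Si](C(C)C)(C(C)C)C(C)C | intermediate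
25 | 5-chloro biaryl ether | Clc1ccc(O[C@]2(C)CC[C@]3(C)CC[C@@H](C(C)(C)O[Si](CC)(CC)CC)C[C@H]3C2)c(-c2ccc(O[Si](C(C)C)(C(C)C)C(C)C)c(CC=C)c2)c1 | intermediate
26 | bis-silylated target | C=CCc1ccc(O[C@]2(C)CC[C@]3(C)CC[C@@H](C(C)(C)O[Si](CC)(CC)CC)C[C@H]3C2)c(-c2ccc(O[Si](C(C)C)(C(C)C)C(C)C)c(CC=C)c2)c1 | intermediate
27 | CNP0342687.1 | C=CCc1ccc(O[C@]2(C)CC[C@]3(C)CC[C@@H](C(C)(C)O)C[C@H]3C2)c(-c2ccc(O)c(CC=C)c2)c1 | target

**Counts**
Total step count: 16. Longest linear sequence: 11 (steps 1–7, 9, 14, 15, 16).

**Steps most likely to fail**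

1. Step 7.
- What may go wrong: electron transfer from the all-alkyl cyclopropane may be too slow or be undone by back-transfer. The radical cation may lose a proton instead of being captured by water. The H-atom transfer may show poor facial selectivity.
- Fallback (known chemistry, from 10, back at 13): dibromocarbene (CHBr3, KOt-Bu, pentane) is added to the α face of the C3=C5 alkene to give the gem-dibromocyclopropane F1.
- AgClO4 and CaCO3 in aqueous acetone then trigger the disrotatory electrocyclic opening of the cyclopropyl bromide, which again enlarges the cyclopentane by the carbene carbon. Water takes the pseudo-axial α path at C3 of the 2-bromoallyl cation and gives the 4-bromo-Δ4-3α-carbinol F2.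
- Li in NH3–THF with t-BuOH removes the vinylic bromine to give the Δ4-3α-carbinol F3.
- Hydroxyl-directed hydrogenation with [Ir(cod)(PCy3)(py)]PF6 and H2 in CH2Cl2 delivers H to the α face of C5 and gives 13.

2. Step 3.
- What may go wrong: aldol closure of the 1,5-diketone on Lewis-acidic titanium, or stalling at the pinacolate stage next to the quaternary centre.

3. Step 9.
- What may go wrong: base-induced aryne formation from the iodonium salt, or slow ligand coupling at the crowded axial alkoxide.
- Fallback (from 13, back at 26): the potassium alkoxide (KHMDS, THF–DMF) displaces fluoride from 3-bromo-4-fluorobenzaldehyde by SNAr to give the aryloxy aldehyde F4.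
- Suzuki–Miyaura coupling of F4 with 24 gives the biaryl aldehyde F5.
- Vinylmagnesium bromide gives the allylic alcohol F6 as a carbinol epimer mixture, and methyl chloroformate with pyridine gives the allylic carbonate F7.
- Palladium-catalysed formate reduction (Pd2(dba)3, PBu3, HCO2H–Et3N) delivers hydride to the benzylic terminus of the π-allyl complex and gives the terminal alkene 26.

**Further compounds**
F1 | step 7 | gem-dibromocyclopropane (CBr2 bridging C3 and C5 on the α face) | C[C@@]12CC[C@]3(C)CC[C@@H](C(C)(C)O[Si](CC)(CC)CC)C[C@]31C2(Br)Br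
F2 | step 7 | 4-bromo-Δ4-3α-carbinol | O[C@]1(C)CC[C@]2(C)CC[C@@H](C(C)(C)O[Si](CC)(CC)CC)CC2=C1Br
F3 | step 7 | Δ4-3α-carbinol | O[C@]1(C)CC[C@]2(C)CC[C@@H](C(C)(C)O[Si](CC)(CC)CC)CC2=C1
F4 | step 9 | 3-bromo-4-(terpenyloxy)benzaldehyde | O=Cc1ccc(O[C@]2(C)CC[C@]3(C)CC[C@@H](C(C)(C)O[Si](CC)(CC)CC)C[C@H]3C2)c(Br)c1
F5 | step 9 | biaryl aldehyde | O=Cc1ccc(O[C@]2(C)CC[C@]3(C)CC[C@@H](C(C)(C)O[Si](CC)(CC)CC)C[C@H]3C2)c(-c2ccc(O[Si](C(C)C)(C(C)C)C(C)C)c(CC=C)c2)c1
F6 | step 9 | 1-arylprop-2-en-1-ol (carbinol epimers) | C=CC(O)c1ccc(O[C@]2(C)CC[C@]3(C)CC[C@@H](C(C)(C)O[Si](CC)(CC)CC)C[C@H]3C2)c(-c2ccc(O[Si](C(C)C)(C(C)C)C(C)C)c(CC=C)c2)c1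
F7 | step 9 | methyl carbonate of F6 | C=CC(OC(=O)OC)c1ccc(O[C@]2(C)CC[C@]3(C)CC[C@@H](C(C)(C)O[Si](CC)(CC)CC)C[C@H]3C2)c(-c2ccc(O[Si](C(C)C)(C(C)C)C(C)C)c(CC=C)c2)c1
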